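**Retrosynthetic overview**
1. Target ⇐ Tamao–Fleming C–Si→C–O oxidation (gives C4=O) plus phenol desilylation of an alkylidene 1,2-oxasilolane.
2. Oxasilolane ⇐ O–SiMe2H-tethered syn-hydrosilylation of an anti homopropargylic α-hydroxy ester; the tether fixes where the ketone oxygen goes.
3. Alkynol ⇐ C3–C4 bond by retentive alkynylalane opening of a trans aryl glycidate (new step); the aryl alkyne ⇐ 4-hydroxybenzaldehyde by prenylation, silylation and one-carbon homologation.
4. Glycidate ⇐ key C–O step: catalytic asymmetric epoxidation of silylated methyl p-coumarate; this oxygen becomes the C2 hydroxyl and relays all stereochemistry.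
5. Ring order: the target is acyclic; the transient rings are the oxirane (step 5) and then the 1,2-oxasilolane (step 7), and both are opened again.

Assumption: common reagents and catalysts are taken as available, and the D-fructose-derived Shi diacetate ketone is assumed to give the (2S,3R)-glycidate, so its enantiomer (L-series, from L-sorbose) is used.

**Step 1**
Reactants: 1 4-hydroxybenzaldehyde; 2 1-bromo-3-methylbut-2-ene (prenyl bromide)
Product: 3 4-hydroxy-3-(3-methylbut-2-en-1-yl)benzaldehyde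
Conditions: KOH (10% aq.), rt, 24–48 h; chromatography to remove the O-prenyl ether
Reagents that add atoms: none
Why: Ortho C-alkylation of an ambident phenoxide in water (hydrogen bonding to O favours C-attack; para position blocked); no stereocentre is formed.

**Step 2**
Reactants: 3 4-hydroxy-3-(3-methylbut-2-en-1-yl)benzaldehyde
Product: 4 4-[(tert-butyldimethylsilyl)oxy]-3-(3-methylbut-2-en-1-yl)benzaldehyde
Conditions: TBSCl, imidazole, DMF, rt
Reagents that add atoms: tert-butyldimethylsilyl chloride, CC(C)(C)[Si](C)(C)Cl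
Why: Standard phenol silylation (Corey silyl ether formation) masks the acidic OH for the organometallic steps; no stereocentre.

**Step 3**
Reactants: 4 4-[(tert-butyldimethylsilyl)oxy]-3-(3-methylbut-2-en-1-yl)benzaldehyde
Product: 5 tert-butyl[4-ethynyl-2-(3-methylbut-2-en-1-yl)phenoxy]dimethylsilane
Conditions: TMSCHN2, LDA (commercial solution), THF, −78 °C, then 4, −78 °C → rt
Reagents that add atoms: (trimethylsilyl)diazomethane, C[Si](C)(C)C=[N+]=[N-]
Why: Colvin rearrangement (Shioiri one-carbon homologation): addition of lithiated TMS-diazomethane, Peterson-type elimination, loss of N2 and 1,2-shift of the alkylidene carbene give the terminal alkyne under aprotic conditions that keep the aryl silyl ether.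

**Step 4**
Reactants: 6 methyl (E)-3-(4-hydroxyphenyl)prop-2-enoate (methyl p-coumarate)
Product: 7 methyl (E)-3-{4-[(tert-butyldimethylsilyl)oxy]phenyl}prop-2-enoate
Conditions: TBSCl, imidazole, DMF, rt
Reagents that add atoms: tert-butyldimethylsilyl chloride, CC(C)(C)[Si](C)(C)Cl
Why: Phenol silylation (Corey protocol) prevents quinone-methide formation from the later epoxide; no stereocentre.

**Step 5**
Reactants: 7 methyl (E)-3-{4-[(tert-butyldimethylsilyl)oxy]phenyl}prop-2-enoate
Product: 8 methyl (2R,3S)-3-{4-[(tert-butyldimethylsilyl)oxy]phenyl}oxirane-2-carboxylate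
Conditions: ent-Shi diacetate ketone (1,2-O-isopropylidene-4,5-di-O-acetyl-L-erythro-2,3-hexodiulo-2,6-pyranose, 25 mol%), Oxone, NaHCO3, Bu4NHSO4 (cat.), MeCN/aq. Na2EDTA, 0 °C
Reagents that add atoms: potassium peroxymonosulfate (active part of Oxone), [K+].[O-]S(=O)(=O)OO
Why: Shi-type asymmetric epoxidation: the chiral dioxirane delivers oxygen to one face of the electron-rich E-cinnamate through a spiro transition state, forming both C–O bonds and setting C2 (R) and C3 (S); this oxygen becomes the C2 hydroxyl of the target.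

**Step 6**
Reactants: 5 tert-butyl[4-ethynyl-2-(3-methylbut-2-en-1-yl)phenoxy]dimethylsilane; 8 methyl (2R,3S)-3-{4-[(tert-butyldimethylsilyl)oxy]phenyl}oxirane-2-carboxylate
Product: 11 methyl (2R,3R)-3-{4-[(tert-butyldimethylsilyl)oxy]phenyl}-5-{4-[(tert-butyldimethylsilyl)oxy]-3-(3-methylbut-2-en-1-yl)phenyl}-2-hydroxypent-4-ynoate, via lithium acetylide 9 (not isolated), via diethylalkynylalane 10 (not isolated)
Conditions: 5 (1.3 equiv), n-BuLi, toluene, 0 °C; Et2AlCl (1.3 equiv), 0 °C → rt; then 8, toluene/CH2Cl2, −40 → 0 °C; aq. Rochelle salt (excess 5 recovered)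
Reagents that add atoms: none
Why: Proposed new method: syn-selective (retentive) SNi alkynylative opening of a 3-aryl glycidate – the Lewis-acidic alane 10 binds the oxirane oxygen (chelated by the ester C=O), the benzylic C3–O bond ionises to a contact ion pair stabilised by the p-silyloxyphenyl group (C2–H already eclipses the aryl, so no rotation is needed), and the resulting aluminate passes its alkynyl group to C3 through a five-membered transition state on the face the oxygen has just left, so the C3–C4 bond forms only at the benzylic carbon and with retention [(2R,3S)-8 → (2R,3R)-11, anti]; the closest known reactions are the cis-opening of 1,2-anhydro sugars by alkynylalanes and the retentive thiol opening of 4-methoxyphenyl glycidates, and a non-coordinating solvent is essential to suppress external (invertive) delivery.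

**Step 7**
Reactants: 11 methyl (2R,3R)-3-{4-[(tert-butyldimethylsilyl)oxy]phenyl}-5-{4-[(tert-butyldimethylsilyl)oxy]-3-(3-methylbut-2-en-1-yl)phenyl}-2-hydroxypent-4-ynoate
Product: 13 methyl (3E,4S,5R)-3-{[4-[(tert-butyldimethylsilyl)oxy]-3-(3-methylbut-2-en-1-yl)phenyl]methylidene}-4-{4-[(tert-butyldimethylsilyl)oxy]phenyl}-2,2-dimethyl-1,2-oxasilolane-5-carboxylate, via dimethylsilyl ether 12 (not isolated)
Conditions: (HMe2Si)2NH, neat, 70 °C, then evaporate; Karstedt catalyst (1 mol% Pt), THF, rt; filtration through Florisil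
Reagents that add atoms: 1,1,3,3-tetramethyldisilazane, C[SiH](C)N[SiH](C)C
Why: O-silylation followed by Pt-catalysed intramolecular syn-hydrosilylation (5-exo-dig, Tamao-type tethered hydrosilylation) puts silicon on C4 only, because the C2–O–Si tether can reach only the proximal alkyne carbon; C2 and C3 are untouched (the C3 descriptor changes from R to S only through CIP priorities).

**Step 8**
Reactants: 13 methyl (3E,4S,5R)-3-{[4-[(tert-butyldimethylsilyl)oxy]-3-(3-methylbut-2-en-1-yl)phenyl]methylidene}-4-{4-[(tert-butyldimethylsilyl)oxy]phenyl}-2,2-dimethyl-1,2-oxasilolane-5-carboxylate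
Product: 15 methyl (2R,3S)-2-hydroxy-3-(4-hydroxyphenyl)-5-[4-hydroxy-3-(3-methylbut-2-en-1-yl)phenyl]-4-oxopentanoate, via bis-TBS ketol 14 (not isolated)
Conditions: 30% H2O2, KHF2, DMF/MeOH (3:1), 0 °C → rt; work-up at pH 6–7, neutral silica
Reagents that add atoms: hydrogen peroxide, OO
Why: Tamao–Fleming oxidation converts the alkenyl C–Si bond into C–O (the enol tautomerises by protonation at C5, so C3 is not touched) and frees the C2–OH, while the same bifluoride in methanol cleaves both phenolic TBS ethers; no new stereocentre is formed and the base-labile C3 centre never meets base.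

**Compound list**
1 | 4-hydroxybenzaldehyde | O=Cc1ccc(O)cc1 | starting material
2 | 1-bromo-3-methylbut-2-ene | CC(C)=CCBr | starting material
3 | 4-hydroxy-3-(3-methylbut-2-en-1-yl)benzaldehyde | O=Cc1ccc(O)c(CC=C(C)C)c1 | intermediate
4 | 4-[(tert-butyldimethylsilyl)oxy]-3-(3-methylbut-2-en-1-yl)benzaldehyde | O=Cc1ccc(O[Si](C)(C)C(C)(C)C)c(CC=C(C)C)c1 | intermediate
5 | tert-butyl[4-ethynyl-2-(3-methylbut-2-en-1-yl)phenoxy]dimethylsilane | C#Cc1ccc(O[Si](C)(C)C(C)(C)C)c(CC=C(C)C)c1 | intermediate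
6 | methyl (E)-3-(4-hydroxyphenyl)prop-2-enoate | COC(=O)/C=C/c1ccc(O)cc1 | starting material
7 | methyl (E)-3-{4-[(tert-butyldimethylsilyl)oxy]phenyl}prop-2-enoate | COC(=O)/C=C/c1ccc(O[Si](C)(C)C(C)(C)C)cc1 | intermediate
8 | methyl (2R,3S)-3-{4-[(tert-butyldimethylsilyl)oxy]phenyl}oxirane-2-carboxylate | COC(=O)[C@@H]1O[C@H]1c2ccc(O[Si](C)(C)C(C)(C)C)cc2 | intermediate
9 | lithium {4-[(tert-butyldimethylsilyl)oxy]-3-(3-methylbut-2-en-1-yl)phenyl}acetylide | [Li]C#Cc1ccc(O[Si](C)(C)C(C)(C)C)c(CC=C(C)C)c1 | intermediate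
10 | diethyl({4-[(tert-butyldimethylsilyl)oxy]-3-(3-methylbut-2-en-1-yl)phenyl}ethynyl)alane | CC[Al](CC)C#Cc1ccc(O[Si](C)(C)C(C)(C)C)c(CC=C(C)C)c1 | intermediate
11 | methyl (2R,3R)-3-{4-[(tert-butyldimethylsilyl)oxy]phenyl}-5-{4-[(tert-butyldimethylsilyl)oxy]-3-(3-methylbut-2-en-1-yl)phenyl}-2-hydroxypent-4-ynoate | COC(=O)[C@H](O)[C@@H](C#Cc1ccc(O[Si](C)(C)C(C)(C)C)c(CC=C(C)C)c1)c2ccc(O[Si](C)(C)C(C)(C)C)cc2 | intermediate
12 | methyl (2R,3R)-3-{4-[(tert-butyldimethylsilyl)oxy]phenyl}-5-{4-[(tert-butyldimethylsilyl)oxy]-3-(3-methylbut-2-en-1-yl)phenyl}-2-[(dimethylsilyl)oxy]pent-4-ynoate | COC(=O)[C@H](O[SiH](C)C)[C@@H](C#Cc1ccc(O[Si](C)(C)C(C)(C)C)c(CC=C(C)C)c1)c2ccc(O[Si](C)(C)C(C)(C)C)cc2 | intermediate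
13 | methyl (3E,4S,5R)-3-{[4-[(tert-butyldimethylsilyl)oxy]-3-(3-methylbut-2-en-1-yl)phenyl]methylidene}-4-{4-[(tert-butyldimethylsilyl)oxy]phenyl}-2,2-dimethyl-1,2-oxasilolane-5-carboxylate | COC(=O)[C@@H]1O[Si](C)(C)/C(=C/c2ccc(O[Si](C)(C)C(C)(C)C)c(CC=C(C)C)c2)[C@H]1c3ccc(O[Si](C)(C)C(C)(C)C)cc3 | intermediate
14 | methyl (2R,3S)-3-{4-[(tert-butyldimethylsilyl)oxy]phenyl}-5-{4-[(tert-butyldimethylsilyl)oxy]-3-(3-methylbut-2-en-1-yl)phenyl}-2-hydroxy-4-oxopentanoate | COC(=O)[C@H](O)[C@@H](C(=O)Cc1ccc(O[Si](C)(C)C(C)(C)C)c(CC=C(C)C)c1)c2ccc(O[Si](C)(C)C(C)(C)C)cc2 | intermediate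
15 | methyl (2R,3S)-2-hydroxy-3-(4-hydroxyphenyl)-5-[4-hydroxy-3-(3-methylbut-2-en-1-yl)phenyl]-4-oxopentanoate | COC(=O)[C@H](O)[C@@H](C(=O)Cc1ccc(O)c(CC=C(C)C)c1)c1ccc(O)cc1 | target

**Step count and risks**
Total steps: 8. Longest linear sequence: 6 (steps 1, 2, 3, 6, 7, 8).

Most likely to fail, step 6 (the new step). Retention could be incomplete (syn diastereomer from external delivery), or the glycidate could undergo Lewis-acid Meinwald rearrangement before alkynyl transfer. The fallback uses known allenylmetal chemistry; it sets out from 5 and returns at 11. Alkyne 5 is added to commercial 4-[(tert-butyldimethylsilyl)oxy]benzaldehyde by a zinc-mediated catalytic asymmetric alkynylation (ProPhenol/Me2Zn type, ligand enantiomer chosen for the S alcohol). This gives (1S)-1-{4-[(tert-butyldimethylsilyl)oxy]phenyl}-3-{4-[(tert-butyldimethylsilyl)oxy]-3-(3-methylbut-2-en-1-yl)phenyl}prop-2-yn-1-ol F3. Methyl chloroformate and pyridine convert it into the (1S)-propargylic methyl carbonate F4. Pd(0)/Et2Zn umpolung of F4 (anti SN2' oxidative addition, transmetalation to an allenylzinc, cyclic SE2' addition) with methyl glyoxylate then gives the anti adduct 11, with net inversion at the propargylic carbon.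

Second, step 8. The α-aryl β-hydroxy ketone can epimerise at C3, undergo retro-aldol cleavage or dehydrate, and the peroxide step could be sluggish or touch the prenyl group. The fallback avoids silicon and peroxide; it sets out from 11 and returns at 14. Boc2O/DMAP gives methyl (2R,3R)-2-[(tert-butoxycarbonyl)oxy]-3-{4-[(tert-butyldimethylsilyl)oxy]phenyl}-5-{4-[(tert-butyldimethylsilyl)oxy]-3-(3-methylbut-2-en-1-yl)phenyl}pent-4-ynoate F5. A cationic gold(I) catalyst effects the known 6-exo-dig carbonate cyclisation with loss of isobutene, giving methyl (4R,5S,6Z)-6-{[4-[(tert-butyldimethylsilyl)oxy]-3-(3-methylbut-2-en-1-yl)phenyl]methylidene}-5-{4-[(tert-butyldimethylsilyl)oxy]phenyl}-2-oxo-1,3-dioxane-4-carboxylate F6. Dilute aqueous acid in MeCN hydrolyses this enol carbonate with loss of CO2 to ketol 14, which KHF2/MeOH desilylates to 15.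

Third, step 1. O-prenylation and over-alkylation compete, so the yield of the C-prenylated phenol is expected to be low (moderate at best). The fallback replaces phenoxide alkylation by cross-coupling; it sets out from 1 and returns at 4. Bromination (Br2, AcOH) gives 3-bromo-4-hydroxybenzaldehyde F1, and TBSCl/imidazole gives 3-bromo-4-[(tert-butyldimethylsilyl)oxy]benzaldehyde F2. A ligand-controlled, linear-selective Suzuki–Miyaura coupling of F2 with commercial prenylboronic acid pinacol ester (Pd catalyst, K3PO4) then gives 4.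

**Further compounds**
F1 | step 1 | 3-bromo-4-hydroxybenzaldehyde | O=Cc1ccc(O)c(Br)c1
F2 | step 1 | 3-bromo-4-[(tert-butyldimethylsilyl)oxy]benzaldehyde | O=Cc1ccc(O[Si](C)(C)C(C)(C)C)c(Br)c1
F3 | step 6 | (1S)-1-{4-[(tert-butyldimethylsilyl)oxy]phenyl}-3-{4-[(tert-butyldimethylsilyl)oxy]-3-(3-methylbut-2-en-1-yl)phenyl}prop-2-yn-1-ol | O[C@H](C#Cc1ccc(O[Si](C)(C)C(C)(C)C)c(CC=C(C)C)c1)c2ccc(O[Si](C)(C)C(C)(C)C)cc2
F4 | step 6 | (1S)-1-{4-[(tert-butyldimethylsilyl)oxy]phenyl}-3-{4-[(tert-butyldimethylsilyl)oxy]-3-(3-methylbut-2-en-1-yl)phenyl}prop-2-yn-1-yl methyl carbonate | COC(=O)O[C@H](C#Cc1ccc(O[Si](C)(C)C(C)(C)C)c(CC=C(C)C)c1)c2ccc(O[Si](C)(C)C(C)(C)C)cc2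
F5 | step 8 | methyl (2R,3R)-2-[(tert-butoxycarbonyl)oxy]-3-{4-[(tert-butyldimethylsilyl)oxy]phenyl}-5-{4-[(tert-butyldimethylsilyl)oxy]-3-(3-methylbut-2-en-1-yl)phenyl}pent-4-ynoate | COC(=O)[C@H](OC(=O)OC(C)(C)C)[C@@H](C#Cc1ccc(O[Si](C)(C)C(C)(C)C)c(CC=C(C)C)c1)c2ccc(O[Si](C)(C)C(C)(C)C)cc2
F6 | step 8 | methyl (4R,5S,6Z)-6-{[4-[(tert-butyldimethylsilyl)oxy]-3-(3-methylbut-2-en-1-yl)phenyl]methylidene}-5-{4-[(tert-butyldimethylsilyl)oxy]phenyl}-2-oxo-1,3-dioxane-4-carboxylate | COC(=O)[C@@H]1OC(=O)O/C(=C\c2ccc(O[Si](C)(C)C(C)(C)C)c(CC=C(C)C)c2)[C@H]1c3ccc(O[Si](C)(C)C(C)(C)C)cc3
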